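The readings stem from a simulated flask for an exercise; the scatter is artificial.

Partner is the single-handed reagent that turns both substrates into products. The readings never show it, and I take it to come from the solid reagent, which starts undissolved, so I look for a number in which it drops out.

| flask | left-handed substrate | right-handed substrate | solid reagent | remark | time |
|---|---|---|---|---|---|
| cedar | 0.35 M | 0.35 M | 0.75 M | run made earlier |  |
| birch | 0.55 M | 0.55 M | 0.75 M | run made earlier |  |
| alder | 0.25 M | 0.25 M | 0.38 M | run made earlier |  |
| flask | 0.25 M | 0.25 M | 0.750 M |  | 6.0 h |

| run | time / h | left-handed product / % | right-handed product / % | left-handed substrate / % |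
|---|---|---|---|---|
| cedar | 1.50 | 5.9 | 3.6 | 43.6 |
| cedar | 3.00 | 14.1 | 7.9 | 35.7 |
| cedar | 5.00 | 21.9 | 12.2 | 27.0 |
| cedar | 6.00 | 26.8 | 14.1 | 23.0 |
| birch | 0.500 | 0.8 | 0.3 | 49.1 |
| birch | 1.00 | 3.6 | 2.0 | 46.6 |
| birch | 2.50 | 10.6 | 4.6 | 40.0 |
| birch | 6.00 | 24.0 | 11.7 | 27.8 |
| alder | 0.500 | 1.6 | 0.5 | 49.2 |
| alder | 1.00 | 4.1 | 1.1 | 46.1 |
| alder | 2.50 | 12.7 | 4.6 | 37.0 |
| alder | 6.00 | 28.8 | 15.5 | 21.1 |

(standard deviation of a reading: 0.5 percentage points)

- partner is single-handed; left-handed substrate and right-handed substrate are mirror images of each other, charged as a racemate, each of them at the stated concentration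
- given per volume of solution although it is solid: solid reagent
- at the start none of the solid reagent is in solution
- an excess is the difference of the two amounts in percent of their sum
- an excess is below zero if the other one leads
- the handed part of partner does not stay in what it makes, so the products of the two hands are mirror images too

- excess of left-handed product over right-handed product in the product at 40 min
- excess of left-handed product over right-handed product in the product at 6.0 h
- part of the left-handed substrate and right-handed substrate charged together that has reacted at 6.0 h

I build the flask up one process at a time. First comes the main step alone: with partner held steady, each substrate falls pseudo-first-order, and the two logarithms of the fraction left stand in a fixed ratio. I take right-handed substrate as its share of the charge less right-handed product. At 6.00 h, cedar gives 2.34, birch 2.20 and alder 2.33. Their mean, 2.29, is my selectivity factor s, the logarithm of the fraction of left-handed substrate left over that of right-handed substrate. At the start, the excess is s less one over s plus one, 39.2%.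

Next I let the substrates run down. Left-handed substrate goes faster, so the excess falls as conversion grows.

Then I add the solid and whatever else happens to partner. I assume that both hands react with the same partner and at first order in it, so that these processes change how far the run gets, not s. I measure that distance by the logarithm of one over the fraction of right-handed substrate left: cedar 0.331, birch 0.267, and alder, with about half the solid, 0.371. Extending the birch-to-cedar line to the flask's charge gives 0.364. My reckoning for the flask is then 69.5% of right-handed substrate left and 43.5% of left-handed. That makes 43.5% reacted and an excess of 29.9% at 6.0 h, with close to 39.2% at 40 min.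

The forecast says 33%, 30.5% and 45%, and holds that “solid loading barely affects the rate”. It stands below me at 40 min and slightly above me in conversion.

The flask gives 37.6%, 28.8% and 44.5%.

    partner → decomposed reagent (k = 1.60 × 10⁻⁵ s⁻¹)
    partner ⇌ dormant form (K = 0.830, k = 5.10 × 10⁻⁵ s⁻¹)
    partner + left-handed substrate → left-handed product (k = 5.80 × 10⁻⁴ M⁻¹ s⁻¹)
    solid reagent ⇌ partner, rate k4*(cs4 - [partner]) while solid is left; crystals form when [partner] > cs4 (solubility = 0.120 M, k = 3.30 × 10⁻⁴ s⁻¹)
    partner + right-handed substrate → right-handed product (k = 2.60 × 10⁻⁴ M⁻¹ s⁻¹)

At 2.40 h the flask's partner goes into left-handed product 1.9 times as fast as into right-handed product, and at 6.00 h the flask keeps 43% of its left-handed substrate against 68% of its right-handed. Raised to the power s, that right-handed fraction gives 41.8% for left-handed substrate. The neighbour charged with 0.19 M of solid reagent reacts less, 29.2% against 44.5%. Its 80% of right-handed substrate gives 60.0% by the same power, and it keeps 61% of left-handed substrate.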